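The target is a 1,4-dicarbonyl compound: ester carbon C12 and aldehyde carbon C11 sit on the adjacent ring-B (cyclohexene) carbons C8 and C9, so both ends of the C8–C9 bond are α-carbonyl carbons of like polarity. The route makes this bond last. C8 is turned into an electrophile as a (Z)-vinyl bromide and joined to the C9 aldehyde enolate by palladium catalysis; this single operation closes ring B, delivers the complete ene-ester/aldehyde array and sets C9. Its precursor is a fully substituted ring-A cyclohexane carrying all other stereocentres, a CH2CHO arm on C10 and a CH2CH=C(Br)CO2Me arm on C5, built from 2-methylcyclohexane-1,3-dione by stereocontrolled steps.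

Key step: step 18

Convention used below: locants C1–C12 are those of the bicyclic target (ring A = C1–C5 and C10, with OH on C1, Cl on C3, methyl-bearing quaternary C4 and C10; ring B = C5–C10 with C7=C8; C11 = aldehyde carbon on C9, C12 = ester carbon on C8). β is the face of ring A that carries the two methyl groups, α the opposite face.

Step 1
Reactants: 1 2-methylcyclohexane-1,3-dione; 2 allyl bromide
Product: 3 2-allyl-2-methylcyclohexane-1,3-dione
Conditions: NaOH (1 M aq), n-Bu4NI (cat.), rt
Reagents that add atoms: none
Why: C-alkylation of the stabilised diketone anion with an allylic halide (any O-allyl enol ether converges on 3 by Claisen rearrangement); no stereocentre is formed.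

Step 2
Reactants: 3 2-allyl-2-methylcyclohexane-1,3-dione
Product: 4 (2R,3R)-2-allyl-3-hydroxy-2-methylcyclohexan-1-one
Conditions: (S)-2-methyl-CBS-oxazaborolidine (20 mol%), BH3·SMe2 (0.6 equiv), THF, −40 °C; MeOH
Reagents that add atoms: none
Why: Corey–Bakshi–Shibata desymmetrisation of the prochiral diketone, in which the catalyst should select the carbonyl group and its face (quaternary carbon as the large group, R carbinol expected) while hydride enters from the methyl side, so the hydroxyl ends cis to the allyl group and C3 and C4 are fixed.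

Step 3
Reactants: 4 (2R,3R)-2-allyl-3-hydroxy-2-methylcyclohexan-1-one
Product: 5 (2S,3S)-2-allyl-3-chloro-2-methylcyclohexan-1-one
Conditions: PPh3, N-chlorosuccinimide, THF, 0 °C → rt
Reagents that add atoms: N-chlorosuccinimide, ClN1C(=O)CCC1=O
Why: Appel-type deoxychlorination, in which SN2 displacement of the oxyphosphonium group with inversion should put chlorine trans to the allyl group (3β); displacement next to a quaternary carbon is slow but known for closely related 3-hydroxy-2,2-dialkylcyclohexanones, and the β-chloro ketone cannot eliminate because C4 bears no hydrogen.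

Step 4
Reactants: 5 (2S,3S)-2-allyl-3-chloro-2-methylcyclohexan-1-one
Product: 7 (5S,6S)-6-allyl-5-chloro-6-methylcyclohex-2-en-1-one, via silyl enol ether 6 (not isolated)
Conditions: LiN(i-Pr)2, Me3SiCl, THF, −78 °C; then Pd(OAc)2 (1.0 equiv), MeCN, rt
Reagents that add atoms: none
Why: Saegusa–Ito oxidation; the ketone can enolise only toward C10 because C4 is quaternary, so a single enone should result and no stereocentre is touched.

Step 5
Reactants: 7 (5S,6S)-6-allyl-5-chloro-6-methylcyclohex-2-en-1-one
Product: 9 (2S,3S,5R)-2-allyl-3-chloro-5-hydroxy-2-methylcyclohexan-1-one, via boryl ketone 8 (not isolated)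
Conditions: B2pin2, CuCl (5 mol%), Xantphos (5 mol%), NaOt-Bu (10 mol%), MeOH, THF, rt; then NaBO3·4H2O, THF/H2O
Reagents that add atoms: sodium perborate (NaBO3), [Na+].[O-]OB=O
Why: copper-catalysed conjugate borylation followed by stereoretentive C–B oxidation; the boryl–copper should add to C1 trans to the C3 chlorine (the usual trans-3,5 outcome for 5-substituted cyclohexenones), which gives the 1α-hydroxyl.

Step 6
Reactants: 9 (2S,3S,5R)-2-allyl-3-chloro-5-hydroxy-2-methylcyclohexan-1-one; 10 tert-butyl(2-iodoethoxy)dimethylsilane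
Product: 11 hydroxy ketone bearing CH2CH2OSiMe2t-Bu on C10 (arm anti to the 1α-OH)
Conditions: LiN(i-Pr)2 (2.2 equiv), THF/DMPU, −78 °C; 10, −78 → −20 °C
Reagents that add atoms: none
Why: Fráter–Seebach-type alkylation of the alkoxide–enolate dianion, which can form only at C10 and cannot eliminate; the electrophile should enter anti to the C1 alkoxide, but this C10 centre is planarised again in step 7, so either epimer serves.

Step 7
Reactants: 11 hydroxy ketone bearing CH2CH2OSiMe2t-Bu on C10
Product: 12 C5 ketone with quaternary C10 (10β-Me; 10α-CH2CH2OSiMe2t-Bu; 1α-OSiMe3)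
Conditions: LiN(i-Pr)2 (2.2 equiv), THF, −78 → −40 °C; MeI, −78 °C; then Me3SiCl, −78 → 0 °C
Reagents that add atoms: iodomethane, CI; chlorotrimethylsilane, C[Si](C)(C)Cl
Why: second Fráter–Seebach alkylation, in which methyl iodide should attack the tetrasubstituted enolate anti to the lithium alkoxide on C1, so the methyl group becomes β and the silyloxyethyl arm α (cis to O1) at the new quaternary C10; the alkoxide is capped in the same flask.

Step 8
Reactants: 12 C5 ketone with quaternary C10; 13 ethoxyacetylene
Product: 15 ethyl alkylidene acetate (exocyclic C5=C6H–CO2Et; free 1α-OH), via propargylic alcohol 14 (not isolated)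
Conditions: 13, n-BuLi, THF, −78 °C; 12, −78 → 0 °C; then Sc(OTf)3 (5 mol%), EtOH/CH2Cl2, rt
Reagents that add atoms: none
Why: addition of the small lithium alkynyl ether to the non-enolisable, doubly neopentyl ketone and Meyer–Schuster rearrangement of the tertiary carbinol (no Rupe pathway is open) should give the alkylidene acetate as an inconsequential E/Z mixture, while the acidic ethanol cleaves the trimethylsilyl ether; C5 is set in step 10.

Step 9
Reactants: 15 ethyl alkylidene acetate
Product: 16 alkylidene acetate with the allyl group masked as 2,3-dibromopropyl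
Conditions: Br2 (1.0 equiv), CH2Cl2, −78 °C
Reagents that add atoms: bromine, BrBr
Why: electrophilic anti addition to the electron-rich terminal alkene only (the hindered, conjugated exocyclic alkene is inert), which masks the allyl group for the hydrogenation; the new CHBr centre is not retained.

Step 10
Reactants: 16 dibromide-protected alkylidene acetate
Product: 17 saturated ester (5α-H; 5β-CH2CO2Et)
Conditions: [Ir(cod)(PCy3)(py)]PF6 (10 mol%), H2 (4 atm), CH2Cl2, rt
Reagents that add atoms: none
Why: hydroxyl-directed homogeneous hydrogenation (Crabtree type), in which iridium bound to the C1 hydroxyl should deliver hydrogen to the α face of the C5=C6 bond whatever its geometry, giving 5α-H with the acetate arm β (trans to OH).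

Step 11
Reactants: 17 saturated ester with 2,3-dibromopropyl group
Product: 18 saturated ester with the C4 allyl group restored
Conditions: Zn dust, AcOH, THF, 0 °C → rt
Reagents that add atoms: none
Why: reductive elimination of the vicinal dibromide regenerates the terminal alkene; alkyl chloride, ester and silyl ether are inert to zinc.

Step 12
Reactants: 18 allyl ester with free 1α-OH
Product: 19 C1 tert-butyldimethylsilyl ether of 18
Conditions: t-BuMe2SiOTf, 2,6-lutidine, CH2Cl2, 0 °C
Reagents that add atoms: tert-butyldimethylsilyl triflate, CC(C)(C)[Si](C)(C)OS(=O)(=O)C(F)(F)F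
Why: silylation of the hindered axial secondary alcohol; O1 has to be blocked so that the later C11 aldehyde cannot close to a lactol.

Step 13
Reactants: 19 bis-silyl ether ester
Product: 20 C7 aldehyde (5β-CH2CHO)
Conditions: i-Bu2AlH (1.1 equiv), CH2Cl2, −78 °C; Rochelle salt
Reagents that add atoms: none
Why: partial reduction of the ester through the stable tetrahedral aluminium hemiacetal should stop at the aldehyde.

Step 14
Reactants: 20 C7 aldehyde; 21 methyl (triphenylphosphoranylidene)acetate
Product: 23 methyl (Z)-2-bromo-2-enoate (5β-CH2CH=C(Br)CO2Me), via bromo ylide 22 (not isolated)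
Conditions: 21, N-bromosuccinimide, CH2Cl2, −20 °C; then 20, rt
Reagents that add atoms: N-bromosuccinimide, BrN1C(=O)CCC1=O
Why: Wittig olefination with the stabilised α-bromo ylide made in the flask; the ester should end trans to the alkyl chain, i.e. the (Z)-2-bromo-2-enoate with bromine cis to C6, as the ring closure requires.

Step 15
Reactants: 23 methyl (Z)-2-bromo-2-enoate with C4 allyl group; 24 2-methylbut-3-en-2-ol
Product: 25 bromo-enoate with the complete (E)-CH2CH=CH–C(CH3)2OH side chain on C4
Conditions: second-generation Grubbs catalyst (5 mol%), 24 (10 equiv), CH2Cl2, 40 °C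
Reagents that add atoms: none
Why: olefin cross-metathesis of the terminal allyl group with the tertiary allylic alcohol should be E-selective, and the trisubstituted bromo-enoate does not engage the ruthenium carbene.

Step 16
Reactants: 25 bromo-enoate bis-silyl ether
Product: 26 primary alcohol (10α-CH2CH2OH)
Conditions: HF·pyridine, pyridine, THF, 0 °C
Reagents that add atoms: none
Why: selective desilylation, since the unhindered primary silyl ether should be cleaved much faster than the hindered axial secondary one on C1.

Step 17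
Reactants: 26 primary alcohol
Product: 27 C11 aldehyde (10α-CH2CHO), the cyclisation precursor
Conditions: Dess–Martin periodinane, NaHCO3, CH2Cl2, 0 °C → rt
Reagents that add atoms: none
Why: Dess–Martin oxidation of the primary alcohol under buffered, near-neutral conditions; the tertiary alcohol cannot be oxidised.

Step 18
Reactants: 27 C11 aldehyde with (Z)-2-bromo-2-enoate arm
Product: 28 1-O-tert-butyldimethylsilyl ether of the target (ring B closed; 9β-CHO)
Conditions: Pd2(dba)3 (5 mol%), Xantphos (12 mol%), Cs2CO3 (1.5 equiv), 1,4-dioxane, 70 °C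
Reagents that add atoms: none
Why: Oxidative addition of zerovalent palladium into the C8–Br bond (with retention of the Z geometry) is followed by deprotonation of the aldehyde, formation of the C9-bound palladium enolate and C–C reductive elimination. The closest known reaction type is the palladium-catalysed intramolecular α-alkenylation (and α-arylation) of ketone and aldehyde enolates with vinyl or aryl halides. Ring B closes as a six-membered ring through a seven-membered palladacycle, formally a 6-(enolexo)-endo-trig closure at C8, so the C7=C8 bond ends up endocyclic and conjugated to the ester. The new C9 stereocentre should be controlled by ring A both kinetically and thermodynamically: the formyl group takes the equatorial β position because the axial α position would be 1,3-diaxial to the C1 silyloxy group, and α-face protonation of any dienolate formed gives the same epimer. The step needs C- over O-alkenylation, no aldol reaction or dehydrobromination and no double-bond migration; the single enolisable site (C9H2 next to quaternary C10), the bromide held cis to the tether, a wide-bite-angle ligand and the mild carbonate base should secure this, and the silyl ether on O1 keeps a 9-epimer from being trapped as a lactol.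

Step 19
Reactants: 28 1-O-silyl ether of the target
Product: 29 target compound
Conditions: HF·pyridine, pyridine, THF, rt
Reagents that add atoms: none
Why: fluoride-mediated cleavage of the last silyl ether under mildly acidic, non-basic conditions, so that C9 should not epimerise (a 9-epimer would lactolise with the freed 1α-OH) and the tertiary allylic alcohol is not ionised.

Compound list
1 | 2-methylcyclohexane-1,3-dione | CC1C(=O)CCCC1=O | starting material
2 | allyl bromide (3-bromoprop-1-ene) | C=CCBr | starting material
3 | 2-allyl-2-methylcyclohexane-1,3-dione | C=CCC1(C)C(=O)CCCC1=O | intermediate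
4 | (2R,3R)-2-allyl-3-hydroxy-2-methylcyclohexan-1-one (OH cis to allyl) | O=C1[C@](C)(CC=C)[C@H](O)CCC1 | intermediate
5 | (2S,3S)-2-allyl-3-chloro-2-methylcyclohexan-1-one (C5 ketone; 4β-Me, 4α-allyl, 3β-Cl) | O=C1[C@](C)(CC=C)[C@@H](Cl)CCC1 | intermediate
6 | trimethylsilyl enol ether of 5 (C5–OSiMe3, C5=C10) | C[Si](C)(C)OC=1[C@](C)(CC=C)[C@@H](Cl)CCC=1 | intermediate
7 | (5S,6S)-6-allyl-5-chloro-6-methylcyclohex-2-en-1-one (C5 ketone, C10=C1) | O=C1[C@](C)(CC=C)[C@@H](Cl)CC=C1 | intermediate
8 | 2-allyl-3-chloro-2-methyl-5-(pinacolboryl)cyclohexan-1-one, boron on C1 α (trans to Cl) | O=C1[C@](C)(CC=C)[C@@H](Cl)C[C@H](B2OC(C)(C)C(C)(C)O2)C1 | intermediate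
9 | (2S,3S,5R)-2-allyl-3-chloro-5-hydroxy-2-methylcyclohexan-1-one (1α-OH, 3β-Cl) | O=C1[C@](C)(CC=C)[C@@H](Cl)C[C@H](O)C1 | intermediate
10 | tert-butyl(2-iodoethoxy)dimethylsilane | CC(C)(C)[Si](C)(C)OCCI | starting material
11 | 9 carrying CH2CH2OSiMe2t-Bu on C10 (arm β, anti to the 1α-OH; 10α-H; expected major epimer) | O=C1[C@](C)(CC=C)[C@@H](Cl)C[C@H](O)[C@H]1CCO[Si](C)(C)C(C)(C)C | intermediate
12 | C5 ketone: 4β-Me, 4α-allyl, 3β-Cl, 1α-OSiMe3, 10β-Me, 10α-CH2CH2OSiMe2t-Bu | O=C1[C@](C)(CC=C)[C@@H](Cl)C[C@H](O[Si](C)(C)C)[C@]1(C)CCO[Si](C)(C)C(C)(C)C | intermediate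
13 | ethoxyacetylene (ethoxyethyne) | CCOC#C | starting material
14 | tertiary C5 carbinol of 12 bearing C≡C–OEt (C5 epimers) | CCOC#CC1(O)[C@](C)(CC=C)[C@@H](Cl)C[C@H](O[Si](C)(C)C)[C@]1(C)CCO[Si](C)(C)C(C)(C)C | intermediate
15 | ethyl alkylidene acetate: exocyclic C5=C6H–CO2Et (E/Z), free 1α-OH, other substituents as in 12 | CCOC(=O)C=C1[C@](C)(CC=C)[C@@H](Cl)C[C@H](O)[C@]1(C)CCO[Si](C)(C)C(C)(C)C | intermediate
16 | 15 with the C4 allyl group as 2,3-dibromopropyl (CHBr epimers) | CCOC(=O)C=C1[C@](C)(CC(Br)CBr)[C@@H](Cl)C[C@H](O)[C@]1(C)CCO[Si](C)(C)C(C)(C)C | intermediate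
17 | saturated ester: 5α-H, 5β-CH2CO2Et, 2,3-dibromopropyl on C4, 1α-OH | CCOC(=O)C[C@H]1[C@](C)(CC(Br)CBr)[C@@H](Cl)C[C@H](O)[C@]1(C)CCO[Si](C)(C)C(C)(C)C | intermediate
18 | as 17 with the 4α-allyl group restored | CCOC(=O)C[C@H]1[C@](C)(CC=C)[C@@H](Cl)C[C@H](O)[C@]1(C)CCO[Si](C)(C)C(C)(C)C | intermediate
19 | C1 tert-butyldimethylsilyl ether of 18 | CCOC(=O)C[C@H]1[C@](C)(CC=C)[C@@H](Cl)C[C@H](O[Si](C)(C)C(C)(C)C)[C@]1(C)CCO[Si](C)(C)C(C)(C)C | intermediate
20 | C7 aldehyde: 5β-CH2CHO, bis-silyl ether | O=CC[C@H]1[C@](C)(CC=C)[C@@H](Cl)C[C@H](O[Si](C)(C)C(C)(C)C)[C@]1(C)CCO[Si](C)(C)C(C)(C)C | intermediate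
21 | methyl (triphenylphosphoranylidene)acetate | COC(=O)C=P(c1ccccc1)(c1ccccc1)c1ccccc1 | starting material
22 | methyl bromo(triphenylphosphoranylidene)acetate | COC(=O)C(Br)=P(c1ccccc1)(c1ccccc1)c1ccccc1 | intermediate
23 | methyl (Z)-2-bromo-2-enoate: 5β-CH2CH=C(Br)CO2Me, 4α-allyl, bis-silyl ether | COC(=O)/C(Br)=C/C[C@H]1[C@](C)(CC=C)[C@@H](Cl)C[C@H](O[Si](C)(C)C(C)(C)C)[C@]1(C)CCO[Si](C)(C)C(C)(C)C | intermediate
24 | 2-methylbut-3-en-2-ol | C=CC(C)(C)O | starting material
25 | 23 with the 4α side chain (E)-CH2CH=CH–C(CH3)2OH | COC(=O)/C(Br)=C/C[C@H]1[C@](C)(C/C=C/C(C)(C)O)[C@@H](Cl)C[C@H](O[Si](C)(C)C(C)(C)C)[C@]1(C)CCO[Si](C)(C)C(C)(C)C | intermediate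
26 | 25 with free primary alcohol (10α-CH2CH2OH) | COC(=O)/C(Br)=C/C[C@H]1[C@](C)(C/C=C/C(C)(C)O)[C@@H](Cl)C[C@H](O[Si](C)(C)C(C)(C)C)[C@]1(C)CCO | intermediate
27 | C11 aldehyde (10α-CH2CHO), cyclisation precursor | COC(=O)/C(Br)=C/C[C@H]1[C@](C)(C/C=C/C(C)(C)O)[C@@H](Cl)C[C@H](O[Si](C)(C)C(C)(C)C)[C@]1(C)CC=O | intermediate
28 | 1-O-tert-butyldimethylsilyl ether of the target (trans-fused bicycle, 9β-CHO) | COC(=O)C1=CC[C@H]2[C@](C)(C/C=C/C(C)(C)O)[C@@H](Cl)C[C@H](O[Si](C)(C)C(C)(C)C)[C@]2(C)[C@H]1C=O | intermediate
29 | target, CNP0167913.1 | COC(=O)C1=CC[C@H]2[C@](C)(C/C=C/C(C)(C)O)[C@@H](Cl)C[C@H](O)[C@]2(C)[C@H]1C=O | target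

Total step count: 19. Longest linear sequence: 19 steps (from 1).

Steps most likely to fail

Step 18 (key step). Under the basic conditions the aldehyde enolate may condense with itself, the bromo-enoate may lose HBr, and the product, whose C9–H is doubly activated, may epimerise or let the double bond migrate. The fallback makes the same bond under neutral radical conditions. It sets out from 27 and comes back at 28. Acetylation of the aldehyde enol (Ac2O, Et3N, DMAP) would give the enol acetate F1. Slow addition of Bu3SnH/AIBN (benzene, 80 °C) would generate the C8 vinyl radical, which should cyclise 6-exo onto C9 to give the 11-acetoxy bicycle F2, with the acetoxymethyl group equatorial (β). K2CO3 in MeOH would free the primary alcohol F3, which carries no epimerisable centre, and Dess–Martin oxidation would return 28.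

Step 8. Addition to a ketone flanked by two quaternary carbons may stall, and the tertiary lithium alkoxide may fragment with loss of the C3 chloride. The fallback is an aldol–dehydration sequence; it sets out from 12 and comes back at 15. The cerium enolate of ethyl acetate (LiN(i-Pr)2, EtOAc, then anhydrous CeCl3, THF, −78 °C) would add to 12 to give the β-hydroxy ester F4. Dehydration with Martin sulfurane, for which only the exocyclic direction is available, would give the silyl-protected alkylidene ester F5. Citric acid in MeOH would remove the trimethylsilyl group to give 15.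

Step 6. Alkylation of the dianion with a β-silyloxyethyl iodide may be slow and lose material through elimination of the iodide, O-alkylation and proton transfer. The fallback attaches the arm to an sp2 carbon by cross-coupling; it sets out from 7 and comes back at 11. α-Iodination of the enone (I2, pyridine) would give the 2-iodo enone F6. Negishi coupling with the organozinc reagent made from 10 (Zn dust, DMA; Pd2(dba)3, SPhos) would give the 2-(2-silyloxyethyl) enone F7. Conjugate borylation/oxidation as in step 5, trans to chlorine, would then give 11 as a C10 epimer mixture, which is inconsequential because step 7 planarises C10.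

Further compounds
F1 | step 18 | enol acetate of aldehyde 27 (C9=C11H–OAc, E/Z) | COC(=O)/C(Br)=C/C[C@H]1[C@](C)(C/C=C/C(C)(C)O)[C@@H](Cl)C[C@H](O[Si](C)(C)C(C)(C)C)[C@]1(C)C=COC(C)=O
F2 | step 18 | ring-B-closed 11-acetate (9β-CH2OAc) of the 1-O-silyl ether | COC(=O)C1=CC[C@H]2[C@](C)(C/C=C/C(C)(C)O)[C@@H](Cl)C[C@H](O[Si](C)(C)C(C)(C)C)[C@]2(C)[C@H]1COC(C)=O
F3 | step 18 | ring-B-closed 11-alcohol (9β-CH2OH) of the 1-O-silyl ether | COC(=O)C1=CC[C@H]2[C@](C)(C/C=C/C(C)(C)O)[C@@H](Cl)C[C@H](O[Si](C)(C)C(C)(C)C)[C@]2(C)[C@H]1CO
F4 | step 8 | β-hydroxy ester from 12 (C5 carbinol bearing CH2CO2Et, C5 epimers) | CCOC(=O)CC1(O)[C@](C)(CC=C)[C@@H](Cl)C[C@H](O[Si](C)(C)C)[C@]1(C)CCO[Si](C)(C)C(C)(C)C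
F5 | step 8 | 1-O-trimethylsilyl ether of alkylidene acetate 15 | CCOC(=O)C=C1[C@](C)(CC=C)[C@@H](Cl)C[C@H](O[Si](C)(C)C)[C@]1(C)CCO[Si](C)(C)C(C)(C)C
F6 | step 6 | (5S,6S)-6-allyl-5-chloro-2-iodo-6-methylcyclohex-2-en-1-one | O=C1[C@](C)(CC=C)[C@@H](Cl)CC=C1I
F7 | step 6 | 2-(2-silyloxyethyl) enone (C10 bearing CH2CH2OSiMe2t-Bu, C10=C1) | O=C1[C@](C)(CC=C)[C@@H](Cl)CC=C1CCO[Si](C)(C)C(C)(C)C
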